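Ring A is taken apart at C3–C4 and C5–C10, the retron of an intramolecular Diels–Alder reaction. The gem-dimethyl carbon C4 and the ring-fusion carbon C5 form an isopropylidene ketone dienophile activated by C6 (later the C6 acetate carbon), and C10–C1–C2–C3 is a (Z)-diene whose methyl-bearing terminus becomes quaternary C10. One cycloaddition of an open-chain trienone, tethered through C6–C9, should close rings A and B and set C10 from the C9 stereocentre by allylic strain. The Z-diene enforces a cis ring fusion, which is corrected at C5 by epimerisation next to the C6 ketone.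

Key step: step 12

Remark (assumption): the sense of induction of (R)-BINAP in step 4 is assigned by analogy with rhodium-catalysed conjugate additions to cyclic enones; the enantiomeric ligand would give the antipodal series.
Remark (numbering): labdane numbering (C1–C20) is used for all intermediates; changes of CIP descriptor at C8 and C9 along the route reflect priority changes only, not inversion.

Step 1
Reactants: 1 but-2-yn-1-ol
Product: 3 (Z)-3-iodobut-2-en-1-ol, via cyclic alkenylalanate 2 (not isolated)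
Conditions: NaAlH2(OCH2CH2OMe)2, THF, 0 °C to rt; then I2, −78 to 0 °C
Reagents that add atoms: iodine, II
Why: trans-hydroalumination of the propargylic alcohol places aluminium on C3 cis to the CH2O group in a chelated alanate, and iodinolysis with retention should give the (Z)-iodoalkene (future C10=C1 geometry).

Step 2
Reactants: 3 (Z)-3-iodobut-2-en-1-ol
Product: 4 (Z)-tert-butyl[(3-iodobut-2-en-1-yl)oxy]dimethylsilane
Conditions: t-BuMe2SiCl, imidazole, DMF, rt
Reagents that add atoms: tert-butyldimethylsilyl chloride, CC(C)(C)[Si](C)(C)Cl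
Why: routine silylation protects the primary allylic hydroxyl (future C2 oxygen).

Step 3
Reactants: 4 (Z)-tert-butyl[(3-iodobut-2-en-1-yl)oxy]dimethylsilane
Product: 5 (E)-tert-butyldimethyl{[3-(4,4,5,5-tetramethyl-1,3,2-dioxaborolan-2-yl)but-2-en-1-yl]oxy}silane (boron cis to the CH2OTBS group)
Conditions: bis(pinacolato)diboron, PdCl2(PPh3)2 (cat.), PPh3, KOPh, toluene, 50 °C
Reagents that add atoms: bis(pinacolato)diboron, CC1(C)OB(OC1(C)C)B1OC(C)(C)C(C)(C)O1
Why: Miyaura borylation of an alkenyl iodide proceeds with retention of the double-bond geometry (the descriptor changes only because boron ranks below carbon).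

Step 4
Reactants: 5 (E)-alkenylboronate; 6 5,6-dihydro-2H-pyran-2-one
Product: 7 (R)-4-[(Z)-4-(tert-butyldimethylsilyloxy)but-2-en-2-yl]tetrahydro-2H-pyran-2-one
Conditions: [Rh(OH)(cod)]2 (cat.), (R)-BINAP, KOH (0.1 equiv), 1,4-dioxane/H2O 10:1, 50 °C
Reagents that add atoms: none
Why: rhodium-catalysed asymmetric conjugate addition of the alkenylboronate to the unsaturated lactone (Hayashi–Miyaura reaction) should set C9, with the BINAP ligand selecting the enone face and the alkene geometry retained.

Step 5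
Reactants: 7 lactone; 8 2-bromo-N-methoxy-N-methylacetamide
Product: 10 2-{(3S,4R)-4-[(Z)-4-(tert-butyldimethylsilyloxy)but-2-en-2-yl]-2-oxotetrahydro-2H-pyran-3-yl}-N-methoxy-N-methylacetamide, via lithium enolate 9 (not isolated)
Conditions: LiN(i-Pr)2, THF, −78 °C; then 8, DMPU, −78 to −40 °C
Reagents that add atoms: none
Why: alkylation of the lactone enolate should occur anti to the ring C4 alkenyl group, giving the 3,4-trans lactone and hence the C8/C9 relationship that places both the C17 ester and C11 equatorial on ring B later.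

Step 6
Reactants: 10 trans-disubstituted lactone
Product: 11 methyl (2S,3R,4Z)-6-(tert-butyldimethylsilyloxy)-3-(2-hydroxyethyl)-2-{2-[methoxy(methyl)amino]-2-oxoethyl}-4-methylhex-4-enoate
Conditions: K2CO3 (cat.), MeOH, 0 °C
Reagents that add atoms: methanol, CO
Why: base-catalysed methanolysis opens the six-membered lactone to the methyl ester (C17) and frees the C12 hydroxyl, leaving the amide and silyl ether intact.

Step 7
Reactants: 11 hydroxy ester
Product: 12 methyl (2S,3R,4Z)-6-(tert-butyldimethylsilyloxy)-3-[2-(tert-butyldiphenylsilyloxy)ethyl]-2-{2-[methoxy(methyl)amino]-2-oxoethyl}-4-methylhex-4-enoate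
Conditions: t-BuPh2SiCl, imidazole, DMF, 0 °C to rt
Reagents that add atoms: tert-butyldiphenylsilyl chloride, CC(C)(C)[Si](Cl)(c1ccccc1)c1ccccc1
Why: immediate silylation of the primary alcohol traps the hydroxy ester before it can relactonise and gives a C12 protecting group that outlasts the TBS ether.

Step 8
Reactants: 12 bis-silyl ether
Product: 13 methyl (2S,3R,4Z)-3-[2-(tert-butyldiphenylsilyloxy)ethyl]-6-hydroxy-2-{2-[methoxy(methyl)amino]-2-oxoethyl}-4-methylhex-4-enoate
Conditions: pyridinium p-toluenesulfonate (cat.), MeOH, rt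
Reagents that add atoms: none
Why: mild acid-catalysed methanolysis should cleave the primary allylic TBS ether while the bulkier TBDPS ether survives.

Step 9
Reactants: 13 allylic alcohol
Product: 14 methyl (2S,3R,4Z)-3-[2-(tert-butyldiphenylsilyloxy)ethyl]-2-{2-[methoxy(methyl)amino]-2-oxoethyl}-4-methyl-6-oxohex-4-enoate
Conditions: MnO2, CH2Cl2, rt
Reagents that add atoms: none
Why: MnO2 oxidises allylic alcohols selectively under neutral conditions, which should preserve the Z geometry of the enal.

Step 10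
Reactants: 14 (Z)-enal
Product: 15 methyl (2S,3R,4Z)-3-[2-(tert-butyldiphenylsilyloxy)ethyl]-2-{2-[methoxy(methyl)amino]-2-oxoethyl}-4-methylhepta-4,6-dienoate
Conditions: Ph3PCH3Br, KN(SiMe3)2, THF, −78 to 0 °C
Reagents that add atoms: methyltriphenylphosphonium bromide, C[P+](c1ccccc1)(c1ccccc1)c1ccccc1.[Br-]
Why: Wittig methylenation of the unhindered enal is much faster than attack on the ester or amide and should give the (Z)-1,3-diene (C3=C2–C1=C10).

Step 11
Reactants: 15 dienyl amide; 16 (2-methylprop-1-en-1-yl)magnesium bromide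
Product: 17 methyl (2S,3R,4Z)-3-[2-(tert-butyldiphenylsilyloxy)ethyl]-4-methyl-2-(4-methyl-2-oxopent-3-en-1-yl)hepta-4,6-dienoate
Conditions: THF, −20 to 0 °C; aq. NH4Cl
Reagents that add atoms: none
Why: the Grignard reagent should add once to the N-methoxy-N-methylamide through its stable magnesium chelate (Weinreb ketone synthesis), sparing the α-branched methyl ester and giving the isopropylidene ketone dienophile.

Step 12
Reactants: 17 trienone
Product: 18 methyl (5S,8S,9R,10S)-12-(tert-butyldiphenylsilyloxy)-6-oxo-13,14,15,16-tetranorlabd-1-en-17-oate (rings A and B cis-fused)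
Conditions: Me2AlCl (2.5 equiv), CH2Cl2, −78 to −20 °C
Reagents that add atoms: none
Why: Me2AlCl binds the C6 ketone and the (Z)-diene adds across the isopropylidene enone in a concerted but asynchronous [4+2] cycloaddition, C3–C4 bonding running ahead of C5–C10. The closest known reaction type is the Lewis-acid-promoted type 1 intramolecular Diels–Alder reaction of 1,7,9-decatrien-3-ones. Ring A (a cyclohexene with C1=C2) is the cycloaddition ring formed by both new bonds, and ring B is closed by the C5–C10 bond across the four-atom tether C6–C9 in the fused mode. Because C9 occupies the inner (Z) position of the diene, only the transition state with the tether exo is accessible, so H5 ends up cis to the C10 methyl (cis fusion, corrected in step 14); allylic 1,3-strain holds the C9–H bond in the diene plane, so the dienophile, delivered through C8, adds to the face opposite C11 and sets C10 with its methyl cis to C11. The step needs reactivity at two carbons that become quaternary and attack on one diene face; polarisation by the aluminium-bound ketone, a chair-like ring B with the C8 ester and C11 chain both equatorial, and the low temperature (which suppresses the [1,5]-hydrogen shift of the Z-diene) should secure them.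

Step 13
Reactants: 18 cis-fused octalone
Product: 19 methyl (5S,8S,9R,10S)-12-(tert-butyldiphenylsilyloxy)-6-oxo-13,14,15,16-tetranorlabdan-17-oate (cis-fused)
Conditions: H2 (1 atm), Pd/C, EtOAc, rt
Reagents that add atoms: none
Why: heterogeneous hydrogenation saturates the only alkene (C1=C2) and creates no stereocentre.

Step 14
Reactants: 19 cis-fused decalone
Product: 20 methyl (5R,8S,9R,10S)-12-(tert-butyldiphenylsilyloxy)-6-oxo-13,14,15,16-tetranorlabdan-17-oate (trans-fused)
Conditions: NaOMe, MeOH, 40 °C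
Reagents that add atoms: none
Why: reversible enolisation towards C5 should give the trans-fused decalone, favoured thermodynamically and by protonation of the enolate opposite the C10 and axial C4 methyl groups, while C9 is not acidic at this stage and the C8 ester stays equatorial.

Step 15
Reactants: 20 trans-fused decalone
Product: 22 methyl (5R,9S,10S)-12-(tert-butyldiphenylsilyloxy)-6-oxo-13,14,15,16-tetranorlabd-7-en-17-oate, via silyl enol ether 21 (not isolated)
Conditions: LiN(i-Pr)2, Me3SiCl, THF, −78 °C; then Pd(OAc)2, MeCN, rt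
Reagents that add atoms: none
Why: kinetic enolisation of the ketone towards the C7 methylene followed by Saegusa–Ito oxidation should introduce C7=C8 by β-hydride loss from C8 under non-basic conditions that leave the now γ-acidic C9 untouched.

Step 16
Reactants: 22 enone ester
Product: 23 (5R,6S,9S,10S)-12-(tert-butyldiphenylsilyloxy)-13,14,15,16-tetranorlabd-7-ene-6,17-diol
Conditions: i-Bu2AlH (excess), CH2Cl2, −78 to −20 °C
Reagents that add atoms: none
Why: i-Bu2AlH should reduce the enone carbonyl (1,2) and the conjugated ester in one operation, hydride reaching C6 from the face opposite the C10 and axial C4 methyl groups so that the C6 hydroxyl is cis to the C10 methyl.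

Step 17
Reactants: 23 diol
Product: 24 (5R,6S,9S,10S)-12-(tert-butyldiphenylsilyloxy)-13,14,15,16-tetranorlabd-7-ene-6,17-diyl diacetate
Conditions: Ac2O, pyridine, DMAP, CH2Cl2, 40 °C
Reagents that add atoms: acetic anhydride, CC(=O)OC(C)=O
Why: DMAP-catalysed acetylation esterifies both the primary allylic and the hindered axial secondary hydroxyl.

Step 18
Reactants: 24 diacetate silyl ether
Product: 25 (5R,6S,9S,10S)-12-hydroxy-13,14,15,16-tetranorlabd-7-ene-6,17-diyl diacetate
Conditions: HF·pyridine, pyridine, THF, 0 °C to rt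
Reagents that add atoms: none
Why: buffered HF·pyridine removes the silyl ether without cleaving or shifting the allylic acetates.

Step 19
Reactants: 25 primary alcohol
Product: 26 (5R,6S,9S,10S)-12-oxo-13,14,15,16-tetranorlabd-7-ene-6,17-diyl diacetate
Conditions: Dess–Martin periodinane, NaHCO3, CH2Cl2, rt
Reagents that add atoms: none
Why: buffered Dess–Martin oxidation gives the aldehyde under neutral conditions compatible with the acetates.

Step 20
Reactants: 26 aldehyde; 27 2-(triphenylphosphoranylidene)propanal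
Product: 28 (5R,6S,9S,10S,12E)-14-oxo-15-norlabda-7,12-diene-6,17-diyl diacetate
Conditions: toluene, 80 °C
Reagents that add atoms: none
Why: the stabilised ylide reacts only with the aliphatic aldehyde and should give the (E)-2-methyl enal (Wittig reaction).

Step 21
Reactants: 28 (E)-enal
Product: 29 (5R,6S,9S,10S,12E)-labda-7,12,14-triene-6,17-diyl diacetate (target)
Conditions: Ph3PCH3Br, KN(SiMe3)2, THF, −78 to 0 °C
Reagents that add atoms: methyltriphenylphosphonium bromide, C[P+](c1ccccc1)(c1ccccc1)c1ccccc1.[Br-]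
Why: Wittig methylenation of the enal at low temperature is much faster than attack of the ylide on the acetates and completes the (E)-configured diene side chain.

Compound list
1 | but-2-yn-1-ol | CC#CCO | starting material
2 | sodium cyclic alkenylalanate (3-methyl-2,5-dihydro-1,2-oxaluminole ate complex with two 2-methoxyethoxy ligands) | CC1=CCO[Al-]1(OCCOC)OCCOC.[Na+] | intermediate (not isolated)
3 | (Z)-3-iodobut-2-en-1-ol | C/C(I)=C/CO | intermediate
4 | (Z)-tert-butyl[(3-iodobut-2-en-1-yl)oxy]dimethylsilane | C/C(I)=C/CO[Si](C)(C)C(C)(C)C | intermediate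
5 | (E)-tert-butyldimethyl{[3-(4,4,5,5-tetramethyl-1,3,2-dioxaborolan-2-yl)but-2-en-1-yl]oxy}silane | C/C(B1OC(C)(C)C(C)(C)O1)=C/CO[Si](C)(C)C(C)(C)C | intermediate
6 | 5,6-dihydro-2H-pyran-2-one | O=C1C=CCCO1 | starting material
7 | (R)-4-[(Z)-4-(tert-butyldimethylsilyloxy)but-2-en-2-yl]tetrahydro-2H-pyran-2-one | O=C1C[C@H](/C(C)=C\CO[Si](C)(C)C(C)(C)C)CCO1 | intermediate
8 | 2-bromo-N-methoxy-N-methylacetamide | CON(C)C(=O)CBr | starting material
9 | lithium enolate of lactone 7 | [Li+].[O-]C1=C[C@H](/C(C)=C\CO[Si](C)(C)C(C)(C)C)CCO1 | intermediate (not isolated)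
10 | 2-{(3S,4R)-4-[(Z)-4-(tert-butyldimethylsilyloxy)but-2-en-2-yl]-2-oxotetrahydro-2H-pyran-3-yl}-N-methoxy-N-methylacetamide | O=C1[C@@H](CC(=O)N(C)OC)[C@H](/C(C)=C\CO[Si](C)(C)C(C)(C)C)CCO1 | intermediate
11 | methyl (2S,3R,4Z)-6-(tert-butyldimethylsilyloxy)-3-(2-hydroxyethyl)-2-{2-[methoxy(methyl)amino]-2-oxoethyl}-4-methylhex-4-enoate | COC(=O)[C@@H](CC(=O)N(C)OC)[C@H](/C(C)=C\CO[Si](C)(C)C(C)(C)C)CCO | intermediate
12 | methyl (2S,3R,4Z)-6-(tert-butyldimethylsilyloxy)-3-[2-(tert-butyldiphenylsilyloxy)ethyl]-2-{2-[methoxy(methyl)amino]-2-oxoethyl}-4-methylhex-4-enoate | COC(=O)[C@@H](CC(=O)N(C)OC)[C@H](/C(C)=C\CO[Si](C)(C)C(C)(C)C)CCO[Si](c1ccccc1)(c1ccccc1)C(C)(C)C | intermediate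
13 | methyl (2S,3R,4Z)-3-[2-(tert-butyldiphenylsilyloxy)ethyl]-6-hydroxy-2-{2-[methoxy(methyl)amino]-2-oxoethyl}-4-methylhex-4-enoate | COC(=O)[C@@H](CC(=O)N(C)OC)[C@H](/C(C)=C\CO)CCO[Si](c1ccccc1)(c1ccccc1)C(C)(C)C | intermediate
14 | methyl (2S,3R,4Z)-3-[2-(tert-butyldiphenylsilyloxy)ethyl]-2-{2-[methoxy(methyl)amino]-2-oxoethyl}-4-methyl-6-oxohex-4-enoate | COC(=O)[C@@H](CC(=O)N(C)OC)[C@H](/C(C)=C\C=O)CCO[Si](c1ccccc1)(c1ccccc1)C(C)(C)C | intermediate
15 | methyl (2S,3R,4Z)-3-[2-(tert-butyldiphenylsilyloxy)ethyl]-2-{2-[methoxy(methyl)amino]-2-oxoethyl}-4-methylhepta-4,6-dienoate | COC(=O)[C@@H](CC(=O)N(C)OC)[C@H](/C(C)=C\C=C)CCO[Si](c1ccccc1)(c1ccccc1)C(C)(C)C | intermediate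
16 | (2-methylprop-1-en-1-yl)magnesium bromide | CC(C)=C[Mg]Br | starting material
17 | methyl (2S,3R,4Z)-3-[2-(tert-butyldiphenylsilyloxy)ethyl]-4-methyl-2-(4-methyl-2-oxopent-3-en-1-yl)hepta-4,6-dienoate | COC(=O)[C@@H](CC(=O)C=C(C)C)[C@H](/C(C)=C\C=C)CCO[Si](c1ccccc1)(c1ccccc1)C(C)(C)C | intermediate
18 | methyl (5S,8S,9R,10S)-12-(tert-butyldiphenylsilyloxy)-6-oxo-13,14,15,16-tetranorlabd-1-en-17-oate (cis-fused) | CC(C)(C)[Si](c1ccccc1)(c1ccccc1)OCC[C@@H]1[C@@H](C(=O)OC)CC(=O)[C@H]2C(C)(C)CC=C[C@@]12C | intermediate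
19 | methyl (5S,8S,9R,10S)-12-(tert-butyldiphenylsilyloxy)-6-oxo-13,14,15,16-tetranorlabdan-17-oate (cis-fused) | CC(C)(C)[Si](c1ccccc1)(c1ccccc1)OCC[C@@H]1[C@@H](C(=O)OC)CC(=O)[C@H]2C(C)(C)CCC[C@@]12C | intermediate
20 | methyl (5R,8S,9R,10S)-12-(tert-butyldiphenylsilyloxy)-6-oxo-13,14,15,16-tetranorlabdan-17-oate (trans-fused) | CC(C)(C)[Si](c1ccccc1)(c1ccccc1)OCC[C@@H]1[C@@H](C(=O)OC)CC(=O)[C@@H]2C(C)(C)CCC[C@@]12C | intermediate
21 | 6-trimethylsilyl enol ether (C6=C7) of 20 | CC(C)(C)[Si](c1ccccc1)(c1ccccc1)OCC[C@@H]1[C@@H](C(=O)OC)C=C(O[Si](C)(C)C)[C@@H]2C(C)(C)CCC[C@@]12C | intermediate (not isolated)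
22 | methyl (5R,9S,10S)-12-(tert-butyldiphenylsilyloxy)-6-oxo-13,14,15,16-tetranorlabd-7-en-17-oate | CC(C)(C)[Si](c1ccccc1)(c1ccccc1)OCC[C@@H]1C(C(=O)OC)=CC(=O)[C@@H]2C(C)(C)CCC[C@@]12C | intermediate
23 | (5R,6S,9S,10S)-12-(tert-butyldiphenylsilyloxy)-13,14,15,16-tetranorlabd-7-ene-6,17-diol | CC(C)(C)[Si](c1ccccc1)(c1ccccc1)OCC[C@@H]1C(CO)=C[C@H](O)[C@@H]2C(C)(C)CCC[C@@]12C | intermediate
24 | (5R,6S,9S,10S)-12-(tert-butyldiphenylsilyloxy)-13,14,15,16-tetranorlabd-7-ene-6,17-diyl diacetate | CC(C)(C)[Si](c1ccccc1)(c1ccccc1)OCC[C@@H]1C(COC(C)=O)=C[C@H](OC(C)=O)[C@@H]2C(C)(C)CCC[C@@]12C | intermediate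
25 | (5R,6S,9S,10S)-12-hydroxy-13,14,15,16-tetranorlabd-7-ene-6,17-diyl diacetate | OCC[C@@H]1C(COC(C)=O)=C[C@H](OC(C)=O)[C@@H]2C(C)(C)CCC[C@@]12C | intermediate
26 | (5R,6S,9S,10S)-12-oxo-13,14,15,16-tetranorlabd-7-ene-6,17-diyl diacetate | O=CC[C@@H]1C(COC(C)=O)=C[C@H](OC(C)=O)[C@@H]2C(C)(C)CCC[C@@]12C | intermediate
27 | 2-(triphenylphosphoranylidene)propanal | CC(C=O)=P(c1ccccc1)(c1ccccc1)c1ccccc1 | starting material
28 | (5R,6S,9S,10S,12E)-14-oxo-15-norlabda-7,12-diene-6,17-diyl diacetate | O=C/C(C)=C/C[C@@H]1C(COC(C)=O)=C[C@H](OC(C)=O)[C@@H]2C(C)(C)CCC[C@@]12C | intermediate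
29 | (5R,6S,9S,10S,12E)-labda-7,12,14-triene-6,17-diyl diacetate | C=C/C(C)=C/C[C@@H]1C(COC(C)=O)=C[C@H](OC(C)=O)[C@@H]2C(C)(C)CCC[C@@]12C | target

Total step count: 21. Longest linear sequence: 21 steps (1 to 29).

Steps most likely to fail

Step 12. Both new bonds end at carbons that become quaternary, so the cycloaddition may be slower than Lewis-acid-induced oligomerisation or geometric isomerisation of the diene. Fallback: a cationic (ionic) Diels–Alder reaction. From 17, ketalisation with 1,2-bis(trimethylsilyloxy)ethane and catalytic Me3SiOTf at −78 °C would give the 1,3-dioxolane of trienone 17 F1. Stoichiometric Me3SiOTf would then open the dioxolane to a 2-alkoxyallyl cation, a far stronger dienophile, and a stepwise cationic [4+2] reaction under the same allylic-strain control should give the 1,3-dioxolane of octalone 18 F2. Mild aqueous acid would return the route at 18.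

Step 4. Transfer of the α-branched alkenyl group from boron to rhodium may be slow, so that protodeboronation takes over or the enantioselectivity erodes. Fallback: auxiliary-controlled cuprate addition and alkylation. But-3-en-1-ol would be silylated to tert-butyl(but-3-en-1-yloxy)diphenylsilane F3. Cross-metathesis with commercially available (S)-3-acryloyl-4-benzyloxazolidin-2-one under the second-generation Grubbs catalyst RuCl2(PCy3)(H2IMes)(=CHPh) would give (S)-4-benzyl-3-[(E)-5-(tert-butyldiphenylsilyloxy)pent-2-enoyl]oxazolidin-2-one F4. From 4, iodine–lithium exchange (t-BuLi), transmetalation (MgBr2·OEt2, then CuBr·SMe2) and conjugate addition to the magnesium-chelated imide F4, opposite the benzyl group, should set C9 and give the conjugate adduct imide F5. Alkylation of its sodium enolate (NaN(SiMe3)2) with 8, again opposite the benzyl group, would give the alkylated imide F6. Methanolysis (MeOMgBr, MeOH) would release the auxiliary and return the route at 12, bypassing steps 4 to 7.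

Step 14. The base-mediated equilibrium may leave cis-fused ketone if the preference for the trans fusion is smaller than expected next to the C4 gem-dimethyl group. Fallback: kinetic protonation of a regiodefined enol derivative. From 19, silylation under equilibrating conditions (Me3SiI, (Me3Si)2NH, CH2Cl2) would give the more substituted C5=C6 trimethylsilyl enol ether F7. Protodesilylation at low temperature (HF·pyridine buffered with pyridine, −40 °C) should deliver the proton to C5 on the face opposite the C10 and axial C4 methyl groups and give 20.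

Further compounds
F1 | step 12 | 1,3-dioxolane of trienone 17 | COC(=O)[C@@H](CC1(C=C(C)C)OCCO1)[C@H](/C(C)=C\C=C)CCO[Si](c1ccccc1)(c1ccccc1)C(C)(C)C
F2 | step 12 | 1,3-dioxolane of octalone 18 | CC(C)(C)[Si](c1ccccc1)(c1ccccc1)OCC[C@@H]1[C@@H](C(=O)OC)CC3(OCCO3)[C@H]2C(C)(C)CC=C[C@@]12C
F3 | step 4 | tert-butyl(but-3-en-1-yloxy)diphenylsilane | C=CCCO[Si](c1ccccc1)(c1ccccc1)C(C)(C)C
F4 | step 4 | (S)-4-benzyl-3-[(E)-5-(tert-butyldiphenylsilyloxy)pent-2-enoyl]oxazolidin-2-one | O=C(/C=C/CCO[Si](c1ccccc1)(c1ccccc1)C(C)(C)C)N1[C@@H](Cc2ccccc2)COC1=O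
F5 | step 4 | (S)-4-benzyl-3-{(3R,4Z)-6-(tert-butyldimethylsilyloxy)-3-[2-(tert-butyldiphenylsilyloxy)ethyl]-4-methylhex-4-enoyl}oxazolidin-2-one (conjugate adduct imide) | O=C(C[C@H](/C(C)=C\CO[Si](C)(C)C(C)(C)C)CCO[Si](c1ccccc1)(c1ccccc1)C(C)(C)C)N1[C@@H](Cc2ccccc2)COC1=O
F6 | step 4 | (S)-4-benzyl-3-{(2S,3R,4Z)-6-(tert-butyldimethylsilyloxy)-3-[2-(tert-butyldiphenylsilyloxy)ethyl]-2-{2-[methoxy(methyl)amino]-2-oxoethyl}-4-methylhex-4-enoyl}oxazolidin-2-one (alkylated imide) | O=C([C@@H](CC(=O)N(C)OC)[C@H](/C(C)=C\CO[Si](C)(C)C(C)(C)C)CCO[Si](c1ccccc1)(c1ccccc1)C(C)(C)C)N1[C@@H](Cc2ccccc2)COC1=O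
F7 | step 14 | C5=C6 trimethylsilyl enol ether of ketone 19 | CC(C)(C)[Si](c1ccccc1)(c1ccccc1)OCC[C@@H]1[C@@H](C(=O)OC)CC(O[Si](C)(C)C)=C2C(C)(C)CCC[C@@]12C
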